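Read the ends first.

| setting | south-east | east | south | west | south-west |
|---|---|---|---|---|---|
| starting material | 100 mM | 60.0 mM | 100 mM | 100 mM | 250 mM |
| partner | 300 mM | 260 mM | 300 mM | 600 mM | 750 mM |
| free catalyst | 0.500 mM | 0.500 mM | 1.50 mM | 0.500 mM | 0.500 mM |
| time |  |  |  |  | 16 min |

- south-east run (time / min: [product] / mM): 0.71: 4.9; 2.2: 14.6; 4.1: 25.0; 6.5: 35.6; 9.3: 44.5; 13: 51.5; 16: 55.0
- east run (time / min: [product] / mM): 0.71: 3.7; 2.2: 12.3; 4.1: 21.1; 6.5: 29.7; 9.3: 37.9; 13: 44.5; 16: 47.7
- south run (time / min: [product] / mM): 0.71: 13.5; 2.2: 41.2; 4.1: 66.3; 6.5: 85.7; 9.3: 95.1; 13: 98.8; 16: 100.4
- west run (time / min: [product] / mM): 0.71: 3.7; 2.2: 13.7; 4.1: 25.6; 6.5: 36.8; 9.3: 46.1; 13: 53.8; 16: 57.7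

(standard deviation of a reading: 0.3 mM)

- Overall: starting material + partner -> product, with free catalyst as catalyst.
- Constant volume, constant temperature.
- What is held in complexes is read along with the free species.
- "The second partner" is partner.
- An order is taken over about fifteen percent of the charge, up and down.

1. order of the initial rate in [free catalyst], near the charge of the south-east run, the rate being that where two percent of its starting material are product
2. order of the initial rate in [starting material], near the charge of the south-east run, the rate being that where two percent of its starting material are product (one fixed amount of product, the same in the runs compared)
3. the east run starts with 40.0 mM less of starting material and of partner than the south-east run, and with no product. Compared where both hold the same amount of starting material, once fifteen percent of what the east run was charged with has turned into product, is the east run faster, slower or alike (within a tenth)?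
4. product in the south-west run at 16 min, as a share of the starting material charged

The west run is the neighbour of the south-east run: it has the same starting material and free catalyst, but twice the partner. The south-east run makes 110 product per free catalyst charged by its last reading at 16 min; this count of turnovers is the reach, N.

| run | starting material | partner | last product | N |
|---|---|---|---|---|
| south-east | 100 mM | 300 mM | 55.0 mM | 110 |
| west | 100 mM | 600 mM | 57.7 mM | 115 |
| east | 60.0 mM | 260 mM | 47.7 mM | 95.4 |

The last reading of the west run stands higher than that of the south-east run, but the extra partner raises N by a factor of just 1.05. Both runs are still slowing with starting material in the flask: 45.0 mM in the south-east run and 42.3 mM in the west run.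

Between the east and south-east runs, the charge of starting material rises by a factor of 1.67 and N by 1.15, although the charge of partner differs as well. Taken as a power, this gives an exponent m = 0.279.

The south-west run has the free catalyst of the south-east run, with its starting material raised by a factor of 2.50. The reckoning here leaves its extra partner aside and gives N = 142, or 28.4 % of the starting material charged.

The forecast gives 0.95 (0.85 to 1.05) for the order in free catalyst, 0.35 (0.2 to 0.5) for the order in starting material, and faster for the east run. For the south-west run it gives 24.8 % (22.8 % to 27.5 %), holding that “South-west sits near saturation and stalls on the same turnover limit”. The reckoning here stands above that range.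

The flask gives 0.97, 0.42, faster and 26.9 %.

    free catalyst + starting material → catalyst-substrate complex (1158 /M/min)
    catalyst-substrate complex + partner → loaded catalyst (351.6 /M/min)
    loaded catalyst → product + free catalyst (32.58 /min)
    free catalyst + partner ⇌ idle catalyst-reagent complex, settled at all times (10.30 /M)
    2 partner → lost reagent (1.404 /M/min)

The south-west run reaches N = 134, a factor of 1.22 above the south-east run and below the reckoned 142. Its reach at 16 min is lowered by the path from 2 partner to lost reagent: without that path, the same run gives 44.5 %, or N = 223, so the path accounts for 24 % of what is missing. The south run ends differently, with starting material as the limiting reagent: its charge allows N = 66.7, and its last reading gives N = 66.9, from 100.4 mM of product.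

All runs come from a simulation from invented constants; scatter was added.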